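**Assumption:** the target has no stereocentres, so "single enantiomer" is read as the alkene geometries in the SMILES: the chalcone and ferulate C=C are E, and the side-chain trisubstituted C=C is Z (OCH2 cis to ArCH2).

**Retrosynthetic overview**
1. Last step: cleave three aryl acetates selectively, leaving the alkyl ferulate ester intact.
2. Ferulate C–O bond: Mitsunobu esterification of a primary (Z)-allylic alcohol with unprotected trans-ferulic acid.
3. Side chain: the ArCH2–CH= bond is made by Stille coupling of a 3'-bromomethyl chalcone triacetate with (Z)-Bu3Sn–CH=C(CH3)CH2OH. The Z geometry comes from Cu-catalysed anti-carbomagnesiation of propargyl alcohol and is carried through with retention.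
4. Bromomethyl chalcone: Claisen–Schmidt condensation of 2',4'-dihydroxy-3'-methylacetophenone with 4-hydroxybenzaldehyde, peracetylation, then benzylic bromination.
5. No ring is formed in the route; all three benzene rings are purchased.

**Route**

Step 1
Reactants: 1 (2',4'-dihydroxy-3'-methylacetophenone); 2 (4-hydroxybenzaldehyde, 1.2 equiv)
Product: 3, (E)-1-(2,4-dihydroxy-3-methylphenyl)-3-(4-hydroxyphenyl)prop-2-en-1-one
Conditions: 60% aq KOH, EtOH, rt, 48 h; then ice/2 M HCl
Reagents that add atoms: none (2 is the only atom donor and is listed as a reactant)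
Why: Claisen–Schmidt aldol condensation; E1cB dehydration gives the thermodynamically favoured E-enone.

Step 2
Reactants: 3; 4 (acetic anhydride)
Product: 5, (E)-1-(2,4-diacetoxy-3-methylphenyl)-3-(4-acetoxyphenyl)prop-2-en-1-one (chalcone triacetate)
Conditions: Ac2O (5 equiv), pyridine, DMAP (cat.), 0 °C to rt
Reagents that add atoms: acetic anhydride, CC(=O)OC(C)=O
Why: exhaustive O-acetylation, including the chelated 2'-OH, masks the phenols and deactivates the ring for the radical bromination; aryl acetates can later be removed without cleaving an alkyl cinnamate.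

Step 3
Reactants: 5; 6 (N-bromosuccinimide)
Product: 7, (E)-1-[2,4-diacetoxy-3-(bromomethyl)phenyl]-3-(4-acetoxyphenyl)prop-2-en-1-one
Conditions: NBS (1.05 equiv), AIBN (10 mol%), PhCF3, 80 °C, dark
Reagents that add atoms: N-bromosuccinimide, O=C1CCC(=O)N1Br
Why: Wohl–Ziegler benzylic bromination; ArCH3 is the only activated sp3 C–H (the chalcone has no enolisable α-CH), and the deactivated ring and electron-poor enone resist bromine.

Step 4
Reactants: 8 (propargyl alcohol); 9 (methylmagnesium bromide); 10 (tributyltin chloride)
Product: 11, (Z)-2-methyl-3-(tributylstannyl)prop-2-en-1-ol (Sn cis to CH2OH)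
Conditions: MeMgBr (2.5 equiv), CuI (10 mol%), THF, −10 °C to rt; then Bu3SnCl (2 equiv), 0 °C to rt; aq NH4Cl
Reagents that add atoms: methylmagnesium bromide, C[Mg]Br; tributyltin chloride, CCCC[Sn](Cl)(CCCC)CCCC
Why: Cu-catalysed anti-carbomagnesiation of a propargylic alkoxide puts methyl on C2 and gives a five-membered alkenylmagnesium chelate with Mg cis to CH2O; stannylation with retention fixes the Z geometry.

Step 5
Reactants: 7; 11 (1.2 equiv)
Product: 12, (E)-1-{2,4-diacetoxy-3-[(2Z)-4-hydroxy-3-methylbut-2-en-1-yl]phenyl}-3-(4-acetoxyphenyl)prop-2-en-1-one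
Conditions: Pd2(dba)3 (2.5 mol%), AsPh3 (20 mol%), THF, 50 °C; aq KF work-up
Reagents that add atoms: none
Why: Stille coupling of a benzyl bromide with an alkenylstannane proceeds with retention of alkene geometry under neutral conditions that tolerate aryl acetates, the enone and the free OH; no allylic leaving group is present, so no π-allyl scrambling of the Z alkene.

Step 6
Reactants: 12; 13 (trans-ferulic acid, 1.3 equiv)
Product: 14, (2Z)-4-{2,6-diacetoxy-3-[(E)-3-(4-acetoxyphenyl)acryloyl]phenyl}-2-methylbut-2-en-1-yl (E)-3-(4-hydroxy-3-methoxyphenyl)acrylate (gemichalcone A 2',4',4-triacetate)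
Conditions: PPh3 (1.5 equiv), DIAD (1.5 equiv, betaine preformed), THF, 0 °C to rt
Reagents that add atoms: none (13 is a listed reactant; the ester alkyl oxygen comes from its carboxylate)
Why: Mitsunobu esterification activates the carboxylic acid well ahead of the ferulic phenol, so no protection of 13 is needed; SN2 at the primary allylic carbon leaves the Z alkene untouched, and the substrate phenols are acetylated so they cannot cyclise onto the activated alcohol.

Step 7
Reactants: 14
Product: 15, gemichalcone A
Conditions: NH4OAc (10 equiv), MeOH/THF/H2O (4:2:1), rt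
Reagents that add atoms: none
Why: chemoselective solvolysis of aryl acetates (phenoxide leaving groups) over the conjugated alkyl ferulate; the near-neutral buffer avoids chalcone-to-flavanone cyclisation and leaves all three alkene geometries unchanged.

**Compound list**
1 | 2',4'-dihydroxy-3'-methylacetophenone | CC(=O)c1ccc(O)c(C)c1O | starting material
2 | 4-hydroxybenzaldehyde | O=Cc1ccc(O)cc1 | starting material
3 | (E)-1-(2,4-dihydroxy-3-methylphenyl)-3-(4-hydroxyphenyl)prop-2-en-1-one | Cc1c(O)ccc(C(=O)/C=C/c2ccc(O)cc2)c1O | intermediate
4 | acetic anhydride | CC(=O)OC(C)=O | starting material (reagent)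
5 | chalcone triacetate | Cc1c(OC(C)=O)ccc(C(=O)/C=C/c2ccc(OC(C)=O)cc2)c1OC(C)=O | intermediate
6 | N-bromosuccinimide | O=C1CCC(=O)N1Br | starting material (reagent)
7 | 3'-(bromomethyl) chalcone triacetate | BrCc1c(OC(C)=O)ccc(C(=O)/C=C/c2ccc(OC(C)=O)cc2)c1OC(C)=O | intermediate
8 | propargyl alcohol | C#CCO | starting material
9 | methylmagnesium bromide | C[Mg]Br | starting material (reagent)
10 | tributyltin chloride | CCCC[Sn](Cl)(CCCC)CCCC | starting material (reagent)
11 | (Z)-2-methyl-3-(tributylstannyl)prop-2-en-1-ol | OC/C(C)=C\[Sn](CCCC)(CCCC)CCCC | intermediate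
12 | 3'-[(2Z)-4-hydroxy-3-methylbut-2-enyl] chalcone triacetate | OC/C(C)=C\Cc1c(OC(C)=O)ccc(C(=O)/C=C/c2ccc(OC(C)=O)cc2)c1OC(C)=O | intermediate
13 | trans-ferulic acid | COc1cc(/C=C/C(=O)O)ccc1O | starting material
14 | gemichalcone A 2',4',4-triacetate | COc1cc(/C=C/C(=O)OC/C(C)=C\Cc2c(OC(C)=O)ccc(C(=O)/C=C/c3ccc(OC(C)=O)cc3)c2OC(C)=O)ccc1O | intermediate
15 | gemichalcone A | COc1cc(/C=C/C(=O)OC/C(C)=C\Cc2c(O)ccc(C(=O)/C=C/c3ccc(O)cc3)c2O)ccc1O | target

**Totals**
Total steps: 7. Longest linear sequence: 6 (steps 1, 2, 3, 5, 6, 7); step 4 is a one-step side branch.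

**Steps most likely to fail, with fallbacks**
1. Step 3 (benzylic bromination of a crowded methyl in the presence of the chalcone alkene). Fallback: brominate and Stille-couple at the acetophenone stage (2,4-diacetoxy-3-methylacetophenone, no alkene present), then build the enone afterwards by exchanging acetates for MOM ethers and running a base Claisen–Schmidt with 4-(methoxymethoxy)benzaldehyde.
2. Step 5 (Stille coupling of a di-ortho-substituted benzyl bromide; risk of homocoupling or destannylation). Fallback: switch to an aryl–allyl disconnection. Trap the step 4 alkenylmagnesium with I2, protect the alcohol, then convert via the vinyllithium and formaldehyde, followed by an Appel reaction, into a (Z)-4-bromo-2-methylbut-2-enyl silyl ether. Use that bromide to alkylate 3-lithio-1-bromo-2,4-bis(methoxymethoxy)benzene (SN2, geometry retained), then Br/Li exchange, acylation and Claisen–Schmidt.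
3. Step 7 (triple deacetylation without ferulate cleavage or flavanone formation). Fallback: invert the endgame. Fully deacetylate alcohol 12 first, then acylate only the aliphatic OH with vinyl ferulate under lipase (CAL-B) catalysis, so no deprotection follows ester formation.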